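**Retrosynthetic overview**

1. The (R)-isoflavan is traced back, through desilylation and removal of a C4 hydroxyl, to the cis-(3R,4R)-isoflavan-4-ol and then to a racemic isoflavanone. The C4 carbonyl is a temporary handle that keeps C3 epimerisable, so an asymmetric transfer hydrogenation with dynamic kinetic resolution can set C3.
2. Ring C of the isoflavanone is opened at O1–C2 and at C4–C4a. This gives a one-pot [3+3] annulation of an O,C-dilithiated ring A phenol (prenyl in place) with the N-methoxy-N-methyl amide of a 2-arylacrylic acid (ring B with its pyran ring in place).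
3. Enabling feature: in ring A, O1 and its ortho carbon C4a (marked by bromine) are a 1,3-O,C-dinucleophile, matched by the 1,3-dielectrophile C4(=O)–C3(aryl)=C2H2. The C4 oxygen lies ortho to O1 and para to O7 on ring A, so it can later be ionised off.
4. Both halves come from one mono-silylated 4-bromoresorcinol: iodination and Stille prenylation give the ring A phenol; propargyl ether Claisen cyclisation and Negishi coupling with a 2-bromoacrylamide give the ring B acrylamide.
5. Ring order: rings A and B are bought as arenes, the 2,2-dimethylpyran ring on ring B is closed in step 5, and ring C is closed in step 8.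

Key step: step 8

Assumption: compounds 1, 4, 6, 10 and 11 are taken as catalogue compounds, and the configuration to be made at C3 of ring C is (R), as read from the target SMILES.

Step 1
Reactants: 1 4-bromobenzene-1,3-diol (4-bromoresorcinol)
Product: 2 2-bromo-5-(triisopropylsilyloxy)phenol
Conditions: TIPSCl (1.0 equiv), imidazole (2.0 equiv), CH2Cl2, 0 °C
Reagents that add atoms: triisopropylsilyl chloride, CC(C)[Si](Cl)(C(C)C)C(C)C
Why: Silyl ether formation with a bulky silyl chloride should select the unhindered hydroxyl para to bromine over the hydroxyl flanked by bromine.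

Step 2
Reactants: 2 2-bromo-5-(triisopropylsilyloxy)phenol
Product: 3 2-bromo-4-iodo-5-(triisopropylsilyloxy)phenol
Conditions: NIS (1.05 equiv), MeCN, 0 °C
Reagents that add atoms: N-iodosuccinimide, O=C1CCC(=O)N1I
Why: Electrophilic aromatic iodination of a phenol should go para to the free hydroxyl, because the only other activated carbon lies between the two oxygen substituents and is more hindered.

Step 3
Reactants: 3 2-bromo-4-iodo-5-(triisopropylsilyloxy)phenol; 4 tributyl(3-methylbut-2-en-1-yl)stannane
Product: 5 2-bromo-4-(3-methylbut-2-en-1-yl)-5-(triisopropylsilyloxy)phenol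
Conditions: Pd(PPh3)4 (5 mol%), DMF, 80 °C
Reagents that add atoms: none
Why: Stille coupling should occur at the C–I bond well before the C–Br bond and transfer the prenyl group through its primary carbon, and the free hydroxyl is para to the prenyl group and cannot cyclise onto it.

Step 4
Reactants: 2 2-bromo-5-(triisopropylsilyloxy)phenol; 6 3-chloro-3-methylbut-1-yne
Product: 7 [4-bromo-3-(2-methylbut-3-yn-2-yloxy)phenoxy]triisopropylsilane
Conditions: DBU (1.5 equiv), CuCl2·2H2O (1 mol%), MeCN, 0 °C → rt
Reagents that add atoms: none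
Why: Copper-catalysed O-alkylation of a phenol with a tertiary propargylic chloride should give the aryl 1,1-dimethylpropargyl ether, and the aryl silyl ether is stable to DBU.

Step 5
Reactants: 7 [4-bromo-3-(2-methylbut-3-yn-2-yloxy)phenoxy]triisopropylsilane
Product: 9 8-bromo-2,2-dimethyl-5-(triisopropylsilyloxy)-2H-chromene, via allenyl phenol 8 (not isolated)
Conditions: N,N-diethylaniline, 180 °C
Reagents that add atoms: none
Why: Aromatic propargyl Claisen rearrangement to the only free ortho carbon, then 1,5-hydrogen shift and oxa-6π electrocyclisation, should close the 2,2-dimethylpyran ring.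

Step 6
Reactants: 10 2,3-dibromopropanoyl chloride; 11 N,O-dimethylhydroxylamine hydrochloride
Product: 13 2-bromo-N-methoxy-N-methylprop-2-enamide, via dibromo amide 12 (not isolated)
Conditions: Et3N (3.3 equiv), CH2Cl2, 0 °C → rt
Reagents that add atoms: none
Why: N-Acylation followed by amine-induced E2 loss of HBr from the 2,3-dibromo amide is the standard route to 2-bromoacrylamides.

Step 7
Reactants: 9 8-bromo-2,2-dimethyl-5-(triisopropylsilyloxy)-2H-chromene; 13 2-bromo-N-methoxy-N-methylprop-2-enamide
Product: 16 2-[2,2-dimethyl-5-(triisopropylsilyloxy)-2H-chromen-8-yl]-N-methoxy-N-methylprop-2-enamide, via aryllithium 14 (not isolated), via arylzinc chloride 15 (not isolated)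
Conditions: n-BuLi (1.05 equiv), THF, −78 °C; ZnCl2 (1.1 equiv), −78 °C → rt; 13, Pd(PPh3)4 (5 mol%), THF, rt → 45 °C
Reagents that add atoms: none
Why: Bromine–lithium exchange and transmetalation give an arylzinc that should undergo Negishi coupling at the activated vinylic C–Br bond without adding to the amide carbonyl or the acrylamide double bond.

Step 8
Reactants: 5 2-bromo-4-(3-methylbut-2-en-1-yl)-5-(triisopropylsilyloxy)phenol; 16 2-[2,2-dimethyl-5-(triisopropylsilyloxy)-2H-chromen-8-yl]-N-methoxy-N-methylprop-2-enamide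
Product: 20 racemic 3-[2,2-dimethyl-5-(triisopropylsilyloxy)-2H-chromen-8-yl]-6-(3-methylbut-2-en-1-yl)-7-(triisopropylsilyloxy)chroman-4-one, via dilithio phenoxide 17 (not isolated), via tetrahedral adduct 18 (not isolated), via hydroxy enone 19 (not isolated)
Conditions: 5, t-BuLi (3.1 equiv), THF, −78 °C; then 16 (1.0 equiv), −78 → 0 °C; sat. aq. NH4Cl, then Et3N (cat.), rt
Reagents that add atoms: none
Why: Deprotonation and bromine–lithium exchange turn 5 into the O,C-dilithio species 17, whose aryl carbanion adds to the amide carbonyl of 16 (new bond from the ring A carbon to the future C4) to give the chelated adduct 18; on aqueous quench 18 collapses to the 2-hydroxyaryl α-aryl vinyl ketone 19, whose phenol oxygen adds to the terminal CH2 of the enone (new O1–C2 bond). The closest known reaction types are the acylation of 2-lithiophenoxides by N-methoxy-N-methyl amides and the oxa-Michael closure of 2'-hydroxy-α-methylene deoxybenzoins to isoflavanones. Ring C closes by a 6-endo-trig oxa-Michael addition. C3 is created by protonation of the resulting enolate and is deliberately left racemic, because the C4 ketone keeps it epimerisable for step 9. The step needs 1,2- and not 1,4-addition of the aryllithium, which the chelating N-methoxy-N-methyl amide and the low temperature should secure, and it needs reaction through the carbon ortho to the phenoxide, which the position of the bromine fixes. The silyl ether on the other ring A oxygen keeps that oxygen out of the reaction, and any amine adduct of the enone should revert under the basic finish and drain into the cyclised ketone.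

Step 9
Reactants: 20 racemic 3-[2,2-dimethyl-5-(triisopropylsilyloxy)-2H-chromen-8-yl]-6-(3-methylbut-2-en-1-yl)-7-(triisopropylsilyloxy)chroman-4-one
Product: 21 (3R,4R)-3-[2,2-dimethyl-5-(triisopropylsilyloxy)-2H-chromen-8-yl]-6-(3-methylbut-2-en-1-yl)-7-(triisopropylsilyloxy)chroman-4-ol
Conditions: RuCl(p-cymene)[(R,R)-TsDPEN] (3 mol%), HCO2H/Et3N (5:2), EtOAc, 40 °C
Reagents that add atoms: none
Why: Asymmetric transfer hydrogenation with dynamic kinetic resolution: the α-aryl ketone racemises at C3 through its enol under Et3N while the (R,R)-catalyst should reduce the (3R)-ketone faster and from the face anti to the aryl group, giving the cis alcohol with C4 (R) and C3 (R) and leaving both C=C bonds untouched.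

Step 10
Reactants: 21 (3R,4R)-3-[2,2-dimethyl-5-(triisopropylsilyloxy)-2H-chromen-8-yl]-6-(3-methylbut-2-en-1-yl)-7-(triisopropylsilyloxy)chroman-4-ol
Product: 22 (R)-3-[2,2-dimethyl-5-(triisopropylsilyloxy)-2H-chromen-8-yl]-6-(3-methylbut-2-en-1-yl)-7-(triisopropylsilyloxy)chroman
Conditions: Et3SiH (4 equiv), TFA (3 equiv), CH2Cl2, −40 °C
Reagents that add atoms: none
Why: Ionic deoxygenation: the C4 alcohol ionises easily because the cation is stabilised by O1 (ortho) and the O7 silyl ether (para), Et3SiH should trap it at low temperature, and C3 is not involved and keeps its (R) configuration.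

Step 11
Reactants: 22 (R)-3-[2,2-dimethyl-5-(triisopropylsilyloxy)-2H-chromen-8-yl]-6-(3-methylbut-2-en-1-yl)-7-(triisopropylsilyloxy)chroman
Product: 23 (R)-8-[7-hydroxy-6-(3-methylbut-2-en-1-yl)chroman-3-yl]-2,2-dimethyl-2H-chromen-5-ol
Conditions: TBAF (2.4 equiv), AcOH (2.4 equiv), THF, 0 °C
Reagents that add atoms: none
Why: Fluoride cleaves both aryl silyl ethers under buffered, non-acidic conditions that should leave the prenyl group, the chromene double bond and the stereocentre untouched.

**Compound list**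

1 | 4-bromobenzene-1,3-diol | Oc1ccc(Br)c(O)c1 | starting material
2 | 2-bromo-5-(triisopropylsilyloxy)phenol | Oc1cc(O[Si](C(C)C)(C(C)C)C(C)C)ccc1Br | intermediate
3 | 2-bromo-4-iodo-5-(triisopropylsilyloxy)phenol | Oc1cc(O[Si](C(C)C)(C(C)C)C(C)C)c(I)cc1Br | intermediate
4 | tributyl(3-methylbut-2-en-1-yl)stannane | CC(C)=CC[Sn](CCCC)(CCCC)CCCC | starting material
5 | 2-bromo-4-(3-methylbut-2-en-1-yl)-5-(triisopropylsilyloxy)phenol | Oc1cc(O[Si](C(C)C)(C(C)C)C(C)C)c(CC=C(C)C)cc1Br | intermediate
6 | 3-chloro-3-methylbut-1-yne | CC(C)(Cl)C#C | starting material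
7 | [4-bromo-3-(2-methylbut-3-yn-2-yloxy)phenoxy]triisopropylsilane | C#CC(C)(C)Oc1cc(O[Si](C(C)C)(C(C)C)C(C)C)ccc1Br | intermediate
8 | 2-bromo-6-(3-methylbuta-1,2-dien-1-yl)-5-(triisopropylsilyloxy)phenol (allenyl phenol, not isolated) | CC(C)=C=Cc1c(O)c(Br)ccc1O[Si](C(C)C)(C(C)C)C(C)C | intermediate
9 | 8-bromo-2,2-dimethyl-5-(triisopropylsilyloxy)-2H-chromene | CC1(C)C=Cc2c(O[Si](C(C)C)(C(C)C)C(C)C)ccc(Br)c2O1 | intermediate
10 | 2,3-dibromopropanoyl chloride (racemic) | O=C(Cl)C(Br)CBr | starting material
11 | N,O-dimethylhydroxylamine hydrochloride | CNOC.Cl | starting material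
12 | 2,3-dibromo-N-methoxy-N-methylpropanamide (racemic, not isolated) | CON(C)C(=O)C(Br)CBr | intermediate
13 | 2-bromo-N-methoxy-N-methylprop-2-enamide | CON(C)C(=O)C(Br)=C | intermediate
14 | [2,2-dimethyl-5-(triisopropylsilyloxy)-2H-chromen-8-yl]lithium (not isolated) | [Li]c1ccc(O[Si](C(C)C)(C(C)C)C(C)C)c2C=CC(C)(C)Oc12 | intermediate
15 | chloro[2,2-dimethyl-5-(triisopropylsilyloxy)-2H-chromen-8-yl]zinc (not isolated) | Cl[Zn]c1ccc(O[Si](C(C)C)(C(C)C)C(C)C)c2C=CC(C)(C)Oc12 | intermediate
16 | 2-[2,2-dimethyl-5-(triisopropylsilyloxy)-2H-chromen-8-yl]-N-methoxy-N-methylprop-2-enamide | CON(C)C(=O)C(=C)c1ccc(O[Si](C(C)C)(C(C)C)C(C)C)c2C=CC(C)(C)Oc12 | intermediate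
17 | lithium 2-lithio-4-(3-methylbut-2-en-1-yl)-5-(triisopropylsilyloxy)phenoxide (not isolated) | [Li]Oc1cc(O[Si](C(C)C)(C(C)C)C(C)C)c(CC=C(C)C)cc1[Li] | intermediate
18 | dilithium salt of the carbinolamine from addition of 17 to the amide carbonyl of 16 (tetrahedral adduct, not isolated) | [Li]Oc1cc(O[Si](C(C)C)(C(C)C)C(C)C)c(CC=C(C)C)cc1C(O[Li])(N(C)OC)C(=C)c1ccc(O[Si](C(C)C)(C(C)C)C(C)C)c2C=CC(C)(C)Oc12 | intermediate
19 | 2-[2,2-dimethyl-5-(triisopropylsilyloxy)-2H-chromen-8-yl]-1-[2-hydroxy-5-(3-methylbut-2-en-1-yl)-4-(triisopropylsilyloxy)phenyl]prop-2-en-1-one (not isolated) | Oc1cc(O[Si](C(C)C)(C(C)C)C(C)C)c(CC=C(C)C)cc1C(=O)C(=C)c1ccc(O[Si](C(C)C)(C(C)C)C(C)C)c2C=CC(C)(C)Oc12 | intermediate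
20 | racemic 3-[2,2-dimethyl-5-(triisopropylsilyloxy)-2H-chromen-8-yl]-6-(3-methylbut-2-en-1-yl)-7-(triisopropylsilyloxy)chroman-4-one | CC(C)=CCc1cc2c(cc1O[Si](C(C)C)(C(C)C)C(C)C)OCC(c1ccc(O[Si](C(C)C)(C(C)C)C(C)C)c3C=CC(C)(C)Oc13)C2=O | intermediate
21 | (3R,4R)-3-[2,2-dimethyl-5-(triisopropylsilyloxy)-2H-chromen-8-yl]-6-(3-methylbut-2-en-1-yl)-7-(triisopropylsilyloxy)chroman-4-ol (cis) | CC(C)=CCc1cc2c(cc1O[Si](C(C)C)(C(C)C)C(C)C)OC[C@@H](c1ccc(O[Si](C(C)C)(C(C)C)C(C)C)c3C=CC(C)(C)Oc13)[C@H]2O | intermediate
22 | (R)-3-[2,2-dimethyl-5-(triisopropylsilyloxy)-2H-chromen-8-yl]-6-(3-methylbut-2-en-1-yl)-7-(triisopropylsilyloxy)chroman | CC(C)=CCc1cc2c(cc1O[Si](C(C)C)(C(C)C)C(C)C)OC[C@@H](c1ccc(O[Si](C(C)C)(C(C)C)C(C)C)c3C=CC(C)(C)Oc13)C2 | intermediate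
23 | (R)-8-[7-hydroxy-6-(3-methylbut-2-en-1-yl)chroman-3-yl]-2,2-dimethyl-2H-chromen-5-ol | CC(C)=CCc1cc2c(cc1O)OC[C@@H](c1ccc(O)c3c1OC(C)(C)C=C3)C2 | target

**Step count and risks**

Total steps: 11. Longest linear sequence: 8 steps (steps 1, 4, 5, 7, 8, 9, 10, 11).

Steps most likely to fail:

1. Step 8. The aryllithium may add in the conjugate sense to the acrylamide instead of at the carbonyl, or the liberated N,O-dimethylhydroxylamine may add to the enone and hold it back from ring closure. The fallback builds the same ketone without a Michael acceptor being present during the organolithium step; it sets out from 5 and 9 and comes back at 20. Compound 5 is converted into its dilithio species as before and acylated with N-methoxy-N-methylacetamide to give 1-[2-hydroxy-5-(3-methylbut-2-en-1-yl)-4-(triisopropylsilyloxy)phenyl]ethan-1-one F1. Palladium-catalysed α-arylation of this methyl ketone (as its phenoxide) with bromide 9 (Pd(OAc)2, XPhos, K3PO4, toluene, 80 °C) should give the deoxybenzoin 2-[2,2-dimethyl-5-(triisopropylsilyloxy)-2H-chromen-8-yl]-1-[2-hydroxy-5-(3-methylbut-2-en-1-yl)-4-(triisopropylsilyloxy)phenyl]ethan-1-one F2. Mannich-type α-methylenation with paraformaldehyde and Et2NH in EtOH, with oxa-Michael closure in the same flask, should then deliver isoflavanone 20.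

2. Step 10. The C4 cation may lose a proton toward C3 or take a 1,2-hydride shift from C3 before the silane traps it, which would erode the configuration. The acid may also protonate the chromene or prenyl double bond. The fallback replaces the cationic deoxygenation by a radical one (Barton–McCombie deoxygenation); it sets out from 21 and comes back at 22. Alcohol 21 is treated with 1,1'-thiocarbonyldiimidazole and DMAP in CH2Cl2 to give O-[(3R,4R)-3-[2,2-dimethyl-5-(triisopropylsilyloxy)-2H-chromen-8-yl]-6-(3-methylbut-2-en-1-yl)-7-(triisopropylsilyloxy)chroman-4-yl] 1H-imidazole-1-carbothioate F3. Bu3SnH and AIBN in toluene at 80 °C should then replace the C4–O bond by C–H through a benzylic radical that does not touch C3.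

3. Step 7. The 2-bromoacrylamide may polymerise or take up the organometallic in a conjugate addition before cross-coupling occurs. The fallback builds the acrylamide by carbonyl olefination instead of cross-coupling; it sets out from 9 and comes back at 16. Bromine–lithium exchange on 9 (n-BuLi, THF, −78 °C) and addition of the aryllithium to N,N'-dimethoxy-N,N'-dimethyloxamide should give 2-[2,2-dimethyl-5-(triisopropylsilyloxy)-2H-chromen-8-yl]-N-methoxy-N-methyl-2-oxoacetamide F4. Wittig methylenation of its ketone carbonyl with Ph3P=CH2 (from Ph3PCH3Br and KHMDS, THF, −78 → 0 °C) should then give 16.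

**Further compounds**

F1 | step 8 | 1-[2-hydroxy-5-(3-methylbut-2-en-1-yl)-4-(triisopropylsilyloxy)phenyl]ethan-1-one | CC(=O)c1cc(CC=C(C)C)c(O[Si](C(C)C)(C(C)C)C(C)C)cc1O
F2 | step 8 | 2-[2,2-dimethyl-5-(triisopropylsilyloxy)-2H-chromen-8-yl]-1-[2-hydroxy-5-(3-methylbut-2-en-1-yl)-4-(triisopropylsilyloxy)phenyl]ethan-1-one | O=C(Cc1ccc(O[Si](C(C)C)(C(C)C)C(C)C)c2C=CC(C)(C)Oc12)c1cc(CC=C(C)C)c(O[Si](C(C)C)(C(C)C)C(C)C)cc1O
F3 | step 10 | O-[(3R,4R)-3-[2,2-dimethyl-5-(triisopropylsilyloxy)-2H-chromen-8-yl]-6-(3-methylbut-2-en-1-yl)-7-(triisopropylsilyloxy)chroman-4-yl] 1H-imidazole-1-carbothioate | CC(C)=CCc1cc2c(cc1O[Si](C(C)C)(C(C)C)C(C)C)OC[C@@H](c1ccc(O[Si](C(C)C)(C(C)C)C(C)C)c3C=CC(C)(C)Oc13)[C@H]2OC(=S)n1ccnc1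
F4 | step 7 | 2-[2,2-dimethyl-5-(triisopropylsilyloxy)-2H-chromen-8-yl]-N-methoxy-N-methyl-2-oxoacetamide | CON(C)C(=O)C(=O)c1ccc(O[Si](C(C)C)(C(C)C)C(C)C)c2C=CC(C)(C)Oc12
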